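## Retrosynthetic overview

1. The acid comes from its methyl ester, and the C3–CH2CO2Me bond from a Mukaiyama-type aldol addition of a silyl ketene acetal to the peroxycarbenium ion of a 3-(2-methoxyethoxy)-1,2-dioxolane.
2. The alkoxydioxolane comes from a β-hydroperoxy methyl ketone, whose tertiary C–OOH bond is made by invertive perhydrolysis of a 2,2,4-trisubstituted oxetane.
3. The oxetane comes from a 1,3-diol, made by reductive opening of the Sharpless epoxide of an E-trisubstituted allylic alcohol; that alcohol comes from Negishi carboalumination of a terminal alkyne.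
4. The alkyne comes from (R)-citronellol, which supplies the side-chain methyl stereocentre, and a 5-phenylpentyl Wittig unit.
5. Ring order: oxirane (transient), then oxetane (transient), then the 1,2-dioxolane, the only ring built; the phenyl ring is bought.

Assumption: commercial (R)-(+)-citronellol of at least 97% ee is used. The carbinol centre made in step 12 (destroyed in step 17) and the ketal centre of 25 and 26 (reset in step 19) are carried as epimer mixtures.

## Route

Step 1
Reactants: 1 (R)-citronellol [(3R)-3,7-dimethyloct-6-en-1-ol]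
Product: 2 benzyl (3R)-3,7-dimethyloct-6-en-1-yl ether
Conditions: NaH, BnBr, n-Bu4NI (cat.), THF, 0 °C → rt
Reagents that add atoms: benzyl bromide BrCc1ccccc1
Why: Williamson ether synthesis on a primary alkoxide is dependable and does not touch the remote stereocentre.

Step 2
Reactants: 2 benzyl (3R)-3,7-dimethyloct-6-en-1-yl ether
Product: 4 (4R)-6-(benzyloxy)-4-methylhexanal, via secondary ozonide 3 (not isolated)
Conditions: O3, CH2Cl2, −78 °C (Sudan red 7B end point); then PPh3, −78 °C → rt
Reagents that add atoms: ozone [O-][O+]=O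
Why: Ozonolysis with reductive work-up cleaves only the electron-rich trisubstituted alkene, since the benzyl ether reacts far more slowly, and leaves the stereocentre intact.

Step 3
Reactants: 5 (5-bromopentyl)benzene
Product: 6 triphenyl(5-phenylpentyl)phosphonium bromide
Conditions: PPh3, MeCN, reflux
Reagents that add atoms: triphenylphosphine c1ccc(cc1)P(c1ccccc1)c1ccccc1
Why: SN2 quaternisation of triphenylphosphine by an unhindered primary bromide.

Step 4
Reactants: 6 triphenyl(5-phenylpentyl)phosphonium bromide; 4 (4R)-6-(benzyloxy)-4-methylhexanal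
Product: 8 benzyl (3R,6Z)-3-methyl-11-phenylundec-6-en-1-yl ether, via phosphorus ylide 7 (not isolated)
Conditions: NaN(SiMe3)2, THF, 0 °C; then 4, −78 °C → rt
Reagents that add atoms: none
Why: Wittig olefination with a non-stabilised ylide is reliable for an unhindered aldehyde, and the Z/E ratio is irrelevant because the alkene is hydrogenated next.

Step 5
Reactants: 8 benzyl (3R,6Z)-3-methyl-11-phenylundec-6-en-1-yl ether
Product: 9 (3R)-3-methyl-11-phenylundecan-1-ol
Conditions: H2 (1 atm), Pd/C (10 wt% palladium on carbon), EtOH, rt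
Reagents that add atoms: none
Why: Heterogeneous hydrogenation saturates the alkene and hydrogenolyses the benzyl ether in one operation without affecting the isolated phenyl ring or the stereocentre.

Step 6
Reactants: 9 (3R)-3-methyl-11-phenylundecan-1-ol
Product: 10 (3R)-3-methyl-11-phenylundecanal
Conditions: TEMPO (10 mol%), PhI(OAc)2 (1.1 equiv), CH2Cl2, rt
Reagents that add atoms: none
Why: TEMPO-catalysed oxidation stops cleanly at the aldehyde, whose stereocentre is β to the carbonyl and cannot epimerise.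

Step 7
Reactants: 10 (3R)-3-methyl-11-phenylundecanal
Product: 11 (4R)-4-methyl-12-phenyldodec-1-yne
Conditions: dimethyl (1-diazo-2-oxopropyl)phosphonate, K2CO3, MeOH, 0 °C → rt
Reagents that add atoms: dimethyl (1-diazo-2-oxopropyl)phosphonate CC(=O)C(=[N+]=[N-])P(=O)(OC)OC
Why: Ohira–Bestmann (Seyferth–Gilbert) homologation converts an aldehyde into the terminal alkyne under mild base.

Step 8
Reactants: 11 (4R)-4-methyl-12-phenyldodec-1-yne
Product: 14 (2E,5R)-3,5-dimethyl-13-phenyltridec-2-en-1-ol, via alkenyldimethylalane 12 (not isolated), via lithium alkenylaluminate 13 (not isolated)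
Conditions: AlMe3 (2.5 equiv), Cp2ZrCl2 (0.25 equiv), CH2Cl2, 0 °C → rt; volatiles removed; n-BuLi, hexane/THF, −78 → 0 °C; (CH2O)n, rt; cold 1 M HCl
Reagents that add atoms: trimethylaluminium C[Al](C)C; paraformaldehyde (as formaldehyde) C=O
Why: Negishi zirconium-catalysed carboalumination adds Me–Al syn and regioselectively across the terminal alkyne, and the derived aluminate transfers its alkenyl group to formaldehyde with retention, which fixes the E trisubstituted alkene.

Step 9
Reactants: 14 (2E,5R)-3,5-dimethyl-13-phenyltridec-2-en-1-ol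
Product: 15 [(2S,3S)-3-methyl-3-[(2R)-2-methyl-10-phenyldecyl]oxiran-2-yl]methanol
Conditions: Ti(OiPr)4 (10 mol%), L-(+)-diethyl tartrate (12 mol%), t-BuOOH (2 equiv, in decane), 4 Å MS, CH2Cl2, −20 °C
Reagents that add atoms: tert-butyl hydroperoxide CC(C)(C)OO
Why: Sharpless asymmetric epoxidation with the L-(+)-tartrate catalyst gives the (2S,3S)-epoxide as it does for geraniol, so the quaternary C–O stereocentre is set under reagent control, independently of the remote methyl centre.

Step 10
Reactants: 15 [(2S,3S)-3-methyl-3-[(2R)-2-methyl-10-phenyldecyl]oxiran-2-yl]methanol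
Product: 16 (3S,5R)-3,5-dimethyl-13-phenyltridecane-1,3-diol
Conditions: NaAlH2(OCH2CH2OMe)2, THF, 0 °C → rt; aq. potassium sodium tartrate (KNaC4H4O6)
Reagents that add atoms: none
Why: Directed hydride reduction of a 2,3-epoxy alcohol delivers hydride intramolecularly to C2, giving the 1,3-diol with the C3–O bond, and hence the tertiary stereocentre, retained.

Step 11
Reactants: 16 (3S,5R)-3,5-dimethyl-13-phenyltridecane-1,3-diol
Product: 17 (3S,5R)-3-hydroxy-3,5-dimethyl-13-phenyltridecanal
Conditions: TEMPO (10 mol%), PhI(OAc)2 (1.1 equiv), CH2Cl2, rt; used crude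
Reagents that add atoms: none
Why: TEMPO-catalysed oxidation takes only the primary alcohol, the tertiary one being inert, and the near-neutral conditions avoid retro-aldol cleavage or dehydration of the β-hydroxy aldehyde.

Step 12
Reactants: 17 (3S,5R)-3-hydroxy-3,5-dimethyl-13-phenyltridecanal
Product: 18 (4S,6R)-4,6-dimethyl-14-phenyltetradecane-2,4-diol (C2 epimers)
Conditions: MeMgBr (3 equiv), THF, −78 → 0 °C; aq. NH4Cl
Reagents that add atoms: methylmagnesium bromide C[Mg]Br
Why: Grignard addition to the aldehyde after deprotonation of the tertiary hydroxyl; the new carbinol centre forms without control, which is harmless because it is oxidised to the ketone in step 17.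

Step 13
Reactants: 18 (4S,6R)-4,6-dimethyl-14-phenyltetradecane-2,4-diol (C2 epimers)
Product: 19 (4S,6R)-4-hydroxy-4,6-dimethyl-14-phenyltetradecan-2-yl 4-methylbenzenesulfonate (C2 epimers)
Conditions: TsCl (1.3 equiv), pyridine, DMAP (cat.), CH2Cl2, 0 °C → rt
Reagents that add atoms: 4-methylbenzenesulfonyl chloride Cc1ccc(cc1)S(Cl)(=O)=O
Why: Sulfonylation discriminates fully between the secondary hydroxyl and the hindered tertiary one.

Step 14
Reactants: 19 (4S,6R)-4-hydroxy-4,6-dimethyl-14-phenyltetradecan-2-yl 4-methylbenzenesulfonate (C2 epimers)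
Product: 20 (2S)-2,4-dimethyl-2-[(2R)-2-methyl-10-phenyldecyl]oxetane (C4 epimers)
Conditions: n-BuLi (1.05 equiv), THF, 0 → 60 °C
Reagents that add atoms: none
Why: Intramolecular Williamson etherification (4-exo-tet) of the lithium tertiary alkoxide onto the secondary tosylate leaves the tertiary C–O bond unbroken, so the quaternary centre keeps its configuration.

Step 15
Reactants: 20 (2S)-2,4-dimethyl-2-[(2R)-2-methyl-10-phenyldecyl]oxetane (C4 epimers)
Product: 21 (4R,6R)-4-hydroperoxy-4,6-dimethyl-14-phenyltetradecan-2-ol (C2 epimers)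
Conditions: anhydrous H2O2 (ca. 2 M in Et2O, 10 equiv), Me3SiOTf (0.2 equiv), Et2O, −78 → −20 °C
Reagents that add atoms: hydrogen peroxide OO
Why: Lewis acid-activated perhydrolysis of the oxetane takes place at the tertiary carbon by backside attack of H2O2 on the activated C–O bond, so the tertiary hydroperoxide forms with predominant inversion and carries the C5 configuration of the target.

Step 16
Reactants: 21 (4R,6R)-4-hydroperoxy-4,6-dimethyl-14-phenyltetradecan-2-ol (C2 epimers)
Product: 22 (4R,6R)-4-[(2-methoxypropan-2-yl)peroxy]-4,6-dimethyl-14-phenyltetradecan-2-ol (C2 epimers)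
Conditions: 2-methoxypropene (1.2 equiv), pyridinium p-toluenesulfonate (5 mol%), CH2Cl2, 0 °C
Reagents that add atoms: 2-methoxypropene COC(C)=C
Why: Acid-catalysed peroxyketal formation at the more acidic, more nucleophilic O–O–H group is much faster than ketalisation of the hindered secondary alcohol and masks the hydroperoxide for the oxidation.

Step 17
Reactants: 22 (4R,6R)-4-[(2-methoxypropan-2-yl)peroxy]-4,6-dimethyl-14-phenyltetradecan-2-ol (C2 epimers)
Product: 23 (4R,6R)-4-[(2-methoxypropan-2-yl)peroxy]-4,6-dimethyl-14-phenyltetradecan-2-one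
Conditions: Dess–Martin periodinane (1.5 equiv), pyridine (5 equiv), CH2Cl2, 0 °C → rt
Reagents that add atoms: none
Why: Buffered Dess–Martin oxidation converts the secondary alcohol into the methyl ketone without touching the peroxyketal and removes the uncontrolled carbinol centre.

Step 18
Reactants: 23 (4R,6R)-4-[(2-methoxypropan-2-yl)peroxy]-4,6-dimethyl-14-phenyltetradecan-2-one
Product: 26 (5R)-3-(2-methoxyethoxy)-3,5-dimethyl-5-[(2R)-2-methyl-10-phenyldecyl]-1,2-dioxolane (C3 epimers), via hydroperoxy ketone 24 (not isolated), via 3-hydroxy-1,2-dioxolane 25 (not isolated)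
Conditions: TsOH·H2O (10 mol%), 2-methoxyethanol, rt
Reagents that add atoms: 2-methoxyethanol COCCO
Why: Acid-catalysed transketalisation frees the hydroperoxide, which adds to the ketone (5-exo peroxy hemiketal formation), and the hemiketal hydroxyl is exchanged for the solvent alcohol, closing the 1,2-dioxolane ring with C5 unaffected.

Step 19
Reactants: 26 (5R)-3-(2-methoxyethoxy)-3,5-dimethyl-5-[(2R)-2-methyl-10-phenyldecyl]-1,2-dioxolane (C3 epimers); 27 tert-butyl[(1-methoxyethenyl)oxy]dimethylsilane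
Product: 29 methyl 2-[(3R,5R)-3,5-dimethyl-5-[(2R)-2-methyl-10-phenyldecyl]-1,2-dioxolan-3-yl]acetate, via peroxycarbenium ion 28 (not isolated)
Conditions: TiCl4 (1.1 equiv), 27 (3 equiv), CH2Cl2, −78 °C; aq. NaHCO3; silica chromatography then HPLC
Reagents that add atoms: none
Why: In this Mukaiyama-type aldol addition TiCl4, chelated by the 2-methoxyethoxy group, ionises the peroxy ketal to the peroxycarbenium ion, which the silyl ketene acetal captures to form the C3–CH2 bond; facial selectivity at C3 is low (about 1:1), so the (3R,5R) cis-dimethyl isomer is separated from its C3 epimer by chromatography and assigned by NOE between the two ring methyl groups.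

Step 20
Reactants: 29 methyl 2-[(3R,5R)-3,5-dimethyl-5-[(2R)-2-methyl-10-phenyldecyl]-1,2-dioxolan-3-yl]acetate
Product: 30 2-[(3R,5R)-3,5-dimethyl-5-[(2R)-2-methyl-10-phenyldecyl]-1,2-dioxolan-3-yl]acetic acid
Conditions: LiOH·H2O (3 equiv), THF/H2O 3:1, 0 °C → rt; then cold 1 M HCl to pH 3
Reagents that add atoms: lithium hydroxide [Li+].[OH-]
Why: Saponification of the methyl ester at or below room temperature followed by mild acidification leaves the dialkyl peroxide and both quaternary centres untouched.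

## Compound list

1 | (R)-citronellol, (3R)-3,7-dimethyloct-6-en-1-ol | C[C@H](CCC=C(C)C)CCO | starting material
2 | benzyl (3R)-3,7-dimethyloct-6-en-1-yl ether | C[C@H](CCC=C(C)C)CCOCc1ccccc1 | intermediate
3 | 5-[(3R)-5-(benzyloxy)-3-methylpentyl]-3,3-dimethyl-1,2,4-trioxolane (secondary ozonide, ring carbon epimers, not isolated) | C[C@H](CCC1OOC(C)(C)O1)CCOCc1ccccc1 | intermediate
4 | (4R)-6-(benzyloxy)-4-methylhexanal | C[C@H](CCC=O)CCOCc1ccccc1 | intermediate
5 | (5-bromopentyl)benzene | BrCCCCCc1ccccc1 | starting material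
6 | triphenyl(5-phenylpentyl)phosphonium bromide | [Br-].c1ccc(cc1)CCCCC[P+](c1ccccc1)(c1ccccc1)c1ccccc1 | intermediate
7 | (5-phenylpentylidene)triphenylphosphorane (ylide, not isolated) | c1ccc(cc1)CCCCC=P(c1ccccc1)(c1ccccc1)c1ccccc1 | intermediate
8 | benzyl (3R,6Z)-3-methyl-11-phenylundec-6-en-1-yl ether (Z major) | C[C@H](CC/C=C\CCCCc1ccccc1)CCOCc1ccccc1 | intermediate
9 | (3R)-3-methyl-11-phenylundecan-1-ol | C[C@H](CCCCCCCCc1ccccc1)CCO | intermediate
10 | (3R)-3-methyl-11-phenylundecanal | C[C@H](CCCCCCCCc1ccccc1)CC=O | intermediate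
11 | (4R)-4-methyl-12-phenyldodec-1-yne | C[C@H](CCCCCCCCc1ccccc1)CC#C | intermediate
12 | [(1E,4R)-2,4-dimethyl-12-phenyldodec-1-en-1-yl]dimethylalumane (not isolated) | C[C@H](CCCCCCCCc1ccccc1)C/C(C)=C/[Al](C)C | intermediate
13 | lithium butyl[(1E,4R)-2,4-dimethyl-12-phenyldodec-1-en-1-yl]dimethylaluminate (not isolated) | [Li+].C[C@H](CCCCCCCCc1ccccc1)C/C(C)=C/[Al-](C)(C)CCCC | intermediate
14 | (2E,5R)-3,5-dimethyl-13-phenyltridec-2-en-1-ol | C[C@H](CCCCCCCCc1ccccc1)C/C(C)=C/CO | intermediate
15 | [(2S,3S)-3-methyl-3-[(2R)-2-methyl-10-phenyldecyl]oxiran-2-yl]methanol | C[C@H](CCCCCCCCc1ccccc1)C[C@@]1(C)[C@H](CO)O1 | intermediate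
16 | (3S,5R)-3,5-dimethyl-13-phenyltridecane-1,3-diol | C[C@H](CCCCCCCCc1ccccc1)C[C@](C)(O)CCO | intermediate
17 | (3S,5R)-3-hydroxy-3,5-dimethyl-13-phenyltridecanal | C[C@H](CCCCCCCCc1ccccc1)C[C@](C)(O)CC=O | intermediate
18 | (4S,6R)-4,6-dimethyl-14-phenyltetradecane-2,4-diol (C2 epimers) | C[C@H](CCCCCCCCc1ccccc1)C[C@](C)(O)CC(C)O | intermediate
19 | (4S,6R)-4-hydroxy-4,6-dimethyl-14-phenyltetradecan-2-yl 4-methylbenzenesulfonate (C2 epimers) | C[C@H](CCCCCCCCc1ccccc1)C[C@](C)(O)CC(C)OS(=O)(=O)c1ccc(C)cc1 | intermediate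
20 | (2S)-2,4-dimethyl-2-[(2R)-2-methyl-10-phenyldecyl]oxetane (C4 epimers) | C[C@H](CCCCCCCCc1ccccc1)C[C@@]1(C)CC(C)O1 | intermediate
21 | (4R,6R)-4-hydroperoxy-4,6-dimethyl-14-phenyltetradecan-2-ol (C2 epimers) | C[C@H](CCCCCCCCc1ccccc1)C[C@](OO)(C)CC(C)O | intermediate
22 | (4R,6R)-4-[(2-methoxypropan-2-yl)peroxy]-4,6-dimethyl-14-phenyltetradecan-2-ol (C2 epimers) | C[C@H](CCCCCCCCc1ccccc1)C[C@](OOC(C)(C)OC)(C)CC(C)O | intermediate
23 | (4R,6R)-4-[(2-methoxypropan-2-yl)peroxy]-4,6-dimethyl-14-phenyltetradecan-2-one | C[C@H](CCCCCCCCc1ccccc1)C[C@](OOC(C)(C)OC)(C)CC(C)=O | intermediate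
24 | (4R,6R)-4-hydroperoxy-4,6-dimethyl-14-phenyltetradecan-2-one (not isolated) | C[C@H](CCCCCCCCc1ccccc1)C[C@](OO)(C)CC(C)=O | intermediate
25 | (5R)-3,5-dimethyl-5-[(2R)-2-methyl-10-phenyldecyl]-1,2-dioxolan-3-ol (C3 epimers, not isolated) | C[C@H](CCCCCCCCc1ccccc1)C[C@]1(C)CC(C)(O)OO1 | intermediate
26 | (5R)-3-(2-methoxyethoxy)-3,5-dimethyl-5-[(2R)-2-methyl-10-phenyldecyl]-1,2-dioxolane (C3 epimers) | C[C@H](CCCCCCCCc1ccccc1)C[C@]1(C)CC(C)(OCCOC)OO1 | intermediate
27 | tert-butyl[(1-methoxyethenyl)oxy]dimethylsilane (silyl ketene acetal of methyl acetate) | C=C(OC)O[Si](C)(C)C(C)(C)C | starting material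
28 | (5R)-3,5-dimethyl-5-[(2R)-2-methyl-10-phenyldecyl]-1,2-dioxolan-3-ylium (peroxycarbenium ion, not isolated) | C[C@H](CCCCCCCCc1ccccc1)C[C@]1(C)CC(C)=[O+]O1 | intermediate
29 | methyl 2-[(3R,5R)-3,5-dimethyl-5-[(2R)-2-methyl-10-phenyldecyl]-1,2-dioxolan-3-yl]acetate | C[C@H](CCCCCCCCc1ccccc1)C[C@]1(C)C[C@](C)(CC(=O)OC)OO1 | intermediate
30 | 2-[(3R,5R)-3,5-dimethyl-5-[(2R)-2-methyl-10-phenyldecyl]-1,2-dioxolan-3-yl]acetic acid | C[C@H](CCCCCCCCc1ccccc1)C[C@]1(C)C[C@](C)(CC(=O)O)OO1 | target

## Step count and risks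

Total step count: 20. Longest linear sequence: 19 (steps 1, 2 and 4 to 20, from 1).

The three steps most likely to fail, each with a fallback:

**Step 14, oxetane closure onto a secondary tosylate.** Grob fragmentation or E2 elimination may compete with the 4-exo-tet closure. The fallback sets out from diol 16 and introduces the methyl group after the peroxide instead of before it. The primary hydroxyl of 16 is tosylated (TsCl, pyridine) to (3S,5R)-3-hydroxy-3,5-dimethyl-13-phenyltridecyl 4-methylbenzenesulfonate F1. This closes with KOtBu in THF to (2S)-2-methyl-2-[(2R)-2-methyl-10-phenyldecyl]oxetane F2, now through a primary leaving group. Perhydrolysis as in step 15 gives (3R,5R)-3-hydroperoxy-3,5-dimethyl-13-phenyltridecan-1-ol F3. The O–O–H group is masked with 2-methoxypropene (1.05 equiv, −20 °C) to give (3R,5R)-3-[(2-methoxypropan-2-yl)peroxy]-3,5-dimethyl-13-phenyltridecan-1-ol F4. Buffered Dess–Martin oxidation gives (3R,5R)-3-[(2-methoxypropan-2-yl)peroxy]-3,5-dimethyl-13-phenyltridecanal F5. Chemoselective methyl transfer from MeTi(OiPr)3 (Et2O, −30 °C), which should spare the peroxide, comes back to the route at 22.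

**Step 15, perhydrolysis of the oxetane.** The yield may be low, ionisation may cause elimination, and inversion at the tertiary carbon may be incomplete. The fallback sets out from diol 18, gives up control at C5 and relies on separation. Dess–Martin oxidation gives (4S,6R)-4-hydroxy-4,6-dimethyl-14-phenyltetradecan-2-one F6. Acid-catalysed dehydration (TsOH cat., toluene, reflux) gives (3E,6R)-4,6-dimethyl-14-phenyltetradec-3-en-2-one F7. Acid-catalysed conjugate addition of H2O2 with ring closure (50% H2O2, cat. H2SO4, MeCN, 0 °C → rt) comes back to the route at hemiketal 25. It is now formed together with its C5 epimer (5S)-3,5-dimethyl-5-[(2R)-2-methyl-10-phenyldecyl]-1,2-dioxolan-3-ol F8, and the (5S) series must be removed by HPLC at the ester stage after step 19.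

**Step 19, the C–C bond formation at the peroxycarbenium ion.** The ion may be captured in low yield, and the C3 epimers may be hard to separate as esters. The fallback sets out from 26 and uses allylation of the same cation. TiCl4 and allyltrimethylsilane (CH2Cl2, −78 °C, Hosomi–Sakurai type) give (3S,5R)-3,5-dimethyl-5-[(2R)-2-methyl-10-phenyldecyl]-3-(prop-2-en-1-yl)-1,2-dioxolane F9. It has the same spatial arrangement at C3 as the target; only the descriptor changes, by priority. The C3 epimers are separated at this less polar stage. Ozonolysis in the presence of pyridine (CH2Cl2, −78 °C) gives 2-[(3R,5R)-3,5-dimethyl-5-[(2R)-2-methyl-10-phenyldecyl]-1,2-dioxolan-3-yl]acetaldehyde F10. Oxidation with NaClO2 (NaH2PO4, 2-methyl-2-butene, t-BuOH/H2O) comes back to the route at the target 30.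

## Further compounds

F1 | step 14 | (3S,5R)-3-hydroxy-3,5-dimethyl-13-phenyltridecyl 4-methylbenzenesulfonate | C[C@H](CCCCCCCCc1ccccc1)C[C@](C)(O)CCOS(=O)(=O)c1ccc(C)cc1
F2 | step 14 | (2S)-2-methyl-2-[(2R)-2-methyl-10-phenyldecyl]oxetane | C[C@H](CCCCCCCCc1ccccc1)C[C@@]1(C)CCO1
F3 | step 14 | (3R,5R)-3-hydroperoxy-3,5-dimethyl-13-phenyltridecan-1-ol | C[C@H](CCCCCCCCc1ccccc1)C[C@](OO)(C)CCO
F4 | step 14 | (3R,5R)-3-[(2-methoxypropan-2-yl)peroxy]-3,5-dimethyl-13-phenyltridecan-1-ol | C[C@H](CCCCCCCCc1ccccc1)C[C@](OOC(C)(C)OC)(C)CCO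
F5 | step 14 | (3R,5R)-3-[(2-methoxypropan-2-yl)peroxy]-3,5-dimethyl-13-phenyltridecanal | C[C@H](CCCCCCCCc1ccccc1)C[C@](OOC(C)(C)OC)(C)CC=O
F6 | step 15 | (4S,6R)-4-hydroxy-4,6-dimethyl-14-phenyltetradecan-2-one | C[C@H](CCCCCCCCc1ccccc1)C[C@](C)(O)CC(C)=O
F7 | step 15 | (3E,6R)-4,6-dimethyl-14-phenyltetradec-3-en-2-one | C[C@H](CCCCCCCCc1ccccc1)C/C(C)=C/C(C)=O
F8 | step 15 | (5S)-3,5-dimethyl-5-[(2R)-2-methyl-10-phenyldecyl]-1,2-dioxolan-3-ol (C3 epimers) | C[C@H](CCCCCCCCc1ccccc1)C[C@@]1(C)CC(C)(O)OO1
F9 | step 19 | (3S,5R)-3,5-dimethyl-5-[(2R)-2-methyl-10-phenyldecyl]-3-(prop-2-en-1-yl)-1,2-dioxolane | C[C@H](CCCCCCCCc1ccccc1)C[C@]1(C)C[C@](C)(CC=C)OO1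
F10 | step 19 | 2-[(3R,5R)-3,5-dimethyl-5-[(2R)-2-methyl-10-phenyldecyl]-1,2-dioxolan-3-yl]acetaldehyde | C[C@H](CCCCCCCCc1ccccc1)C[C@]1(C)C[C@](C)(CC=O)OO1
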